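**Strategy.** The route rests on cutting the bond between the exocyclic vinylic CH of the α-alkylidene γ-lactone (ring A) and the first CH2 of the polyene chain. One operation, a one-pot hydroboration/B-alkyl Suzuki–Miyaura coupling, unites the two halves: 9-BBN adds only to the terminal vinyl group of a butenolide-bearing tetraene that ends in a 1,3-diene, and the resulting homoallylic borane couples with the (E)-enol triflate of the (S)-α-formyl lactone with retention of geometry. The step exploits two features: the vinylic CH is the β-carbon of ring A's exocyclic enoate (a masked formyl carbon), and the chain CH2 is homoallylic to the C(CH3)=CH unit, hence a diene terminus.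

Key step: step 11

Assumption: (S)-5-(hydroxymethyl)dihydrofuran-2(3H)-one (from L-glutamic acid), (E)-geranyl acetate and 4-(bromomethyl)furan-2(5H)-one are taken as purchased materials.

**Step 1**
Reactants: 1 (S)-5-(hydroxymethyl)dihydrofuran-2(3H)-one
Product: 2 (S)-5-oxotetrahydrofuran-2-carbaldehyde
Conditions: IBX (1.5 equiv), EtOAc, 75 °C; filter, concentrate, use crude at once
Reagents that add atoms: none
Why: IBX oxidation of the primary alcohol under neutral, non-aqueous conditions should give the α-oxy aldehyde without hydrate formation or epimerisation, the (S) centre coming unchanged from the chiral pool.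

**Step 2**
Reactants: 2 (S)-5-oxotetrahydrofuran-2-carbaldehyde
Product: 3 (S)-5-(2-methylprop-1-en-1-yl)dihydrofuran-2(3H)-one
Conditions: i-PrPPh3I, KN(SiMe3)2, THF, 0 °C; then 2, −78 °C → 0 °C
Reagents that add atoms: isopropyltriphenylphosphonium iodide, CC(C)[P+](c1ccccc1)(c1ccccc1)c1ccccc1.[I-]
Why: Wittig olefination with the non-stabilised isopropylidene ylide is fast at −78 °C and aldehyde-selective over the lactone, so the stereocentre should be retained, and no alkene geometry arises because the new alkene carries two methyl groups.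

**Step 3**
Reactants: 3 (S)-5-(2-methylprop-1-en-1-yl)dihydrofuran-2(3H)-one
Product: 4 (5S)-3-(hydroxymethylidene)-5-(2-methylprop-1-en-1-yl)dihydrofuran-2(3H)-one (enol form of the α-formyl lactone)
Conditions: NaH, HCO2Et, EtOH (cat.), THF, 0 °C → rt; cold dilute HCl to pH 4
Reagents that add atoms: ethyl formate, CCOC=O
Why: Claisen-type formylation of the lactone enolate is driven by formation of the stabilised sodium enolate of the β-formyl lactone, and the γ stereocentre is not acidic and stays untouched.

**Step 4**
Reactants: 4 (5S)-3-(hydroxymethylidene)-5-(2-methylprop-1-en-1-yl)dihydrofuran-2(3H)-one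
Product: 5 [(E)-[(5S)-5-(2-methylprop-1-en-1-yl)-2-oxodihydrofuran-3(2H)-ylidene]methyl] trifluoromethanesulfonate
Conditions: Tf2O, aq. Me4NOH (25%), toluene, 0 °C
Reagents that add atoms: trifluoromethanesulfonic anhydride, O=S(=O)(OS(=O)(=O)C(F)(F)F)C(F)(F)F
Why: O-sulfonylation of the non-chelated tetramethylammonium enolate, which prefers the dipole-minimised arrangement with the enolate oxygen anti to the lactone carbonyl, should favour the (E)-enol triflate as in the E-selective triflation of β-keto esters under such conditions, any Z isomer being removed by chromatography.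

**Step 5**
Reactants: 6 geranyl acetate
Product: 7 (2E,6E)-8-hydroxy-3,7-dimethylocta-2,6-dien-1-yl acetate
Conditions: SeO2 (cat.), t-BuOOH, salicylic acid (cat.), CH2Cl2, rt
Reagents that add atoms: tert-butyl hydroperoxide, CC(C)(C)OO (oxygen source); selenium dioxide, O=[Se]=O (catalytic oxygen carrier)
Why: Riley allylic oxidation (ene reaction followed by a [2,3]-sigmatropic shift) attacks the electron-rich distal trisubstituted alkene at its (E)-methyl group and should give the (E)-allylic alcohol, the alkene next to the acetate being deactivated.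

**Step 6**
Reactants: 7 (2E,6E)-8-hydroxy-3,7-dimethylocta-2,6-dien-1-yl acetate
Product: 8 (2E,6E)-3,7-dimethyl-8-oxoocta-2,6-dien-1-yl acetate
Conditions: MnO2, CH2Cl2, rt
Reagents that add atoms: none
Why: MnO2 oxidises the allylic alcohol selectively to the enal without touching the acetate or the alkene geometry, and any enal already formed in step 5 passes through unchanged.

**Step 7**
Reactants: 8 (2E,6E)-3,7-dimethyl-8-oxoocta-2,6-dien-1-yl acetate
Product: 10 (2E,6E)-3,7-dimethylnona-2,6,8-trien-1-ol, via triene acetate 9 (not isolated)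
Conditions: Ph3PCH3Br, KOt-Bu, THF, −78 → 0 °C; then MeOH, K2CO3 (cat.), rt, same flask
Reagents that add atoms: methyltriphenylphosphonium bromide, C[P+](c1ccccc1)(c1ccccc1)c1ccccc1.[Br-]
Why: Wittig methylenation of the enal should create the terminal 1,3-diene without disturbing the E-trisubstituted alkenes, and in-flask transesterification with methanol removes the acetate.

**Step 8**
Reactants: 10 (2E,6E)-3,7-dimethylnona-2,6,8-trien-1-ol
Product: 11 (2E,6E)-3,7-dimethylnona-2,6,8-trienal
Conditions: MnO2, CH2Cl2, rt, dark
Reagents that add atoms: none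
Why: MnO2 oxidation of a primary allylic alcohol to the enal proceeds with retention of the E geometry (as in geraniol to geranial) and should leave the diene untouched.

**Step 9**
Reactants: 12 4-(bromomethyl)furan-2(5H)-one
Product: 13 diethyl [(5-oxo-2,5-dihydrofuran-3-yl)methyl]phosphonate
Conditions: P(OEt)3, toluene, 110 °C
Reagents that add atoms: triethyl phosphite, CCOP(OCC)OCC
Why: Michaelis–Arbuzov reaction of the primary allylic bromide should give the vinylogous phosphonoacetate, in analogy to the preparation of 4-phosphonocrotonates from 4-bromocrotonates.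

**Step 10**
Reactants: 11 (2E,6E)-3,7-dimethylnona-2,6,8-trienal; 13 diethyl [(5-oxo-2,5-dihydrofuran-3-yl)methyl]phosphonate
Product: 14 4-[(1E,3E,7E)-4,8-dimethyldeca-1,3,7,9-tetraen-1-yl]furan-2(5H)-one
Conditions: 13, LiN(SiMe3)2, THF, −78 °C; then 11, −78 → 0 °C, dark
Reagents that add atoms: none
Why: Horner–Wadsworth–Emmons olefination of the phosphonate anion, stabilised through the butenolide like a 4-phosphonocrotonate anion, should react at the carbon next to phosphorus and give the new disubstituted alkene with E geometry.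

**Step 11**
Reactants: 14 4-[(1E,3E,7E)-4,8-dimethyldeca-1,3,7,9-tetraen-1-yl]furan-2(5H)-one; 5 [(E)-[(5S)-5-(2-methylprop-1-en-1-yl)-2-oxodihydrofuran-3(2H)-ylidene]methyl] trifluoromethanesulfonate
Product: 16 (S,E)-3-[(4E,8E,10E)-4,8-dimethyl-11-(5-oxo-2,5-dihydrofuran-3-yl)undeca-4,8,10-trien-1-ylidene]-5-(2-methylprop-1-en-1-yl)dihydrofuran-2(3H)-one, via homoallylic 9-BBN borane 15 (not isolated)
Conditions: 14, 9-BBN, THF, 0 °C → rt; then 5, PdCl2(dppf)·CH2Cl2 (5 mol%), AsPh3 (10 mol%), aq. K3PO4, DMF, rt, degassed, dark
Reagents that add atoms: none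
Why: 9-BBN adds syn and anti-Markovnikov to the only monosubstituted alkene of 14, the terminal vinyl of the 1,3-diene, to give homoallylic borane 15; zerovalent palladium then inserts into the vinyl C–O bond of triflate 5, phosphate-activated 15 transfers its primary alkyl group to palladium, and reductive elimination forms the CH(sp2)–CH2(sp3) bond. This is a B-alkyl Suzuki–Miyaura coupling of an alkyl-9-BBN with a β-(triflyloxy)enoate, a well-established pairing. No ring is closed and no stereocentre is created; the (S) centre of ring A is untouched, and the exocyclic E geometry is carried over from 5 because oxidative addition and reductive elimination both proceed with retention at the vinyl carbon. The step needs chemoselective hydroboration, secured by the steric preference of 9-BBN for CH2=CH over the trisubstituted, conjugated and electron-poor alkenes and by the slow reaction of lactones with 9-BBN at room temperature. It also needs activation of C–OTf in preference to the allylic C–O bond of ring A, secured by the much faster oxidative addition of the electron-poor vinyl triflate at room temperature. Mild aqueous K3PO4 at room temperature should leave the butenolide and the new α-alkylidene lactone intact.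

**Compound list**
1 | (S)-5-(hydroxymethyl)dihydrofuran-2(3H)-one | OC[C@@H]1CCC(=O)O1 | starting material
2 | (S)-5-oxotetrahydrofuran-2-carbaldehyde | O=C[C@@H]1CCC(=O)O1 | intermediate
3 | (S)-5-(2-methylprop-1-en-1-yl)dihydrofuran-2(3H)-one | CC(C)=C[C@@H]1CCC(=O)O1 | intermediate
4 | (5S)-3-(hydroxymethylidene)-5-(2-methylprop-1-en-1-yl)dihydrofuran-2(3H)-one (enol of the α-formyl lactone, enol geometry not fixed) | CC(C)=C[C@@H]1CC(=CO)C(=O)O1 | intermediate
5 | [(E)-[(5S)-5-(2-methylprop-1-en-1-yl)-2-oxodihydrofuran-3(2H)-ylidene]methyl] trifluoromethanesulfonate | CC(C)=C[C@@H]1C/C(=C\OS(=O)(=O)C(F)(F)F)C(=O)O1 | intermediate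
6 | geranyl acetate, (2E)-3,7-dimethylocta-2,6-dien-1-yl acetate | CC(C)=CCC/C(C)=C/COC(C)=O | starting material
7 | (2E,6E)-8-hydroxy-3,7-dimethylocta-2,6-dien-1-yl acetate | OC/C(C)=C/CC/C(C)=C/COC(C)=O | intermediate
8 | (2E,6E)-3,7-dimethyl-8-oxoocta-2,6-dien-1-yl acetate | O=C/C(C)=C/CC/C(C)=C/COC(C)=O | intermediate
9 | (2E,6E)-3,7-dimethylnona-2,6,8-trien-1-yl acetate | C=C/C(C)=C/CC/C(C)=C/COC(C)=O | intermediate
10 | (2E,6E)-3,7-dimethylnona-2,6,8-trien-1-ol | C=C/C(C)=C/CC/C(C)=C/CO | intermediate
11 | (2E,6E)-3,7-dimethylnona-2,6,8-trienal | C=C/C(C)=C/CC/C(C)=C/C=O | intermediate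
12 | 4-(bromomethyl)furan-2(5H)-one | BrCC1=CC(=O)OC1 | starting material
13 | diethyl [(5-oxo-2,5-dihydrofuran-3-yl)methyl]phosphonate | CCOP(=O)(OCC)CC1=CC(=O)OC1 | intermediate
14 | 4-[(1E,3E,7E)-4,8-dimethyldeca-1,3,7,9-tetraen-1-yl]furan-2(5H)-one | C=C/C(C)=C/CC/C(C)=C/C=C/C1=CC(=O)OC1 | intermediate
15 | 4-[(1E,3E,7E)-10-(9-borabicyclo[3.3.1]nonan-9-yl)-4,8-dimethyldeca-1,3,7-trien-1-yl]furan-2(5H)-one | C1CCC2CCCC1B2CC/C(C)=C/CC/C(C)=C/C=C/C1=CC(=O)OC1 | intermediate
16 | (S,E)-3-[(4E,8E,10E)-4,8-dimethyl-11-(5-oxo-2,5-dihydrofuran-3-yl)undeca-4,8,10-trien-1-ylidene]-5-(2-methylprop-1-en-1-yl)dihydrofuran-2(3H)-one | CC(C)=C[C@@H]1C/C(=C\CC/C(C)=C/CC/C(C)=C/C=C/C2=CC(=O)OC2)C(=O)O1 | target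

**Step count.** Total: 11 steps. Longest linear sequence: 6 steps (steps 5, 6, 7, 8, 10 and 11, from geranyl acetate 6 to 16).

**Steps most likely to fail**

1. Step 11. The coupling may suffer from base-induced opening or γ-deprotonation of the butenolide, hydrolysis of the enol triflate before transmetalation, incomplete site selectivity of the hydroboration, or ionisation of the allylic C–O bond of ring A by palladium. The fallback sets out from 14 and comes back at 16, replacing the basic boron coupling by a base-free zinc coupling that forms the same bond. Tetraene 14 is hydroborated as before to 15, which is oxidised with NaBO3·4H2O to the homoallylic alcohol 4-[(1E,3E,7E)-10-hydroxy-4,8-dimethyldeca-1,3,7-trien-1-yl]furan-2(5H)-one F1. Treatment with I2, PPh3 and imidazole in CH2Cl2 should give the primary iodide 4-[(1E,3E,7E)-10-iodo-4,8-dimethyldeca-1,3,7-trien-1-yl]furan-2(5H)-one F2. Zinc insertion (Zn dust, LiCl, THF) should give iodo[(3E,7E,9E)-4,8-dimethyl-10-(5-oxo-2,5-dihydrofuran-3-yl)deca-3,7,9-trien-1-yl]zinc F3, and Negishi coupling of this with triflate 5 (Pd(PPh3)4, THF/NMP, rt) should give 16.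

2. Step 10. The olefination may be diverted by deprotonation at the ring CH2 of the butenolide and vinylogous aldol pathways, by base-induced decomposition of the lactone, or by erosion of E selectivity. The fallback sets out from 11 and comes back at 14, building the diene–butenolide bond by cross-coupling instead of olefination. Chromium-mediated boron olefination of 11 (Cl2CHB(pin), CrCl2, LiI, THF, rt) should give the (E,E)-dienylboronate 2-[(1E,3E,7E)-4,8-dimethyldeca-1,3,7,9-tetraen-1-yl]-4,4,5,5-tetramethyl-1,3,2-dioxaborolane F4. Suzuki–Miyaura coupling of this with purchased 4-bromofuran-2(5H)-one (BrC1=CC(=O)OC1; PdCl2(dppf), KF, THF/H2O, rt) should give 14.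

3. Step 2. The basic ylide may epimerise the α-oxy aldehyde or attack the lactone carbonyl, and the hindered ylide may react sluggishly. The fallback sets out from 2 and comes back at 3, using a non-basic methylenation followed by metathesis. Methylenation of 2 with Zn, CH2Br2 and TiCl4 (THF/CH2Cl2, 0 °C) should give (S)-5-vinyldihydrofuran-2(3H)-one F5. Cross-metathesis of this with 2-methylbut-2-ene as co-solvent, using second-generation Grubbs catalyst RuCl2(=CHPh)(H2IMes)(PCy3) in CH2Cl2 at 40 °C, should give 3.

**Further compounds**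
F1 | step 11 | 4-[(1E,3E,7E)-10-hydroxy-4,8-dimethyldeca-1,3,7-trien-1-yl]furan-2(5H)-one | OCC/C(C)=C/CC/C(C)=C/C=C/C1=CC(=O)OC1
F2 | step 11 | 4-[(1E,3E,7E)-10-iodo-4,8-dimethyldeca-1,3,7-trien-1-yl]furan-2(5H)-one | ICC/C(C)=C/CC/C(C)=C/C=C/C1=CC(=O)OC1
F3 | step 11 | iodo[(3E,7E,9E)-4,8-dimethyl-10-(5-oxo-2,5-dihydrofuran-3-yl)deca-3,7,9-trien-1-yl]zinc | I[Zn]CC/C(C)=C/CC/C(C)=C/C=C/C1=CC(=O)OC1
F4 | step 10 | 2-[(1E,3E,7E)-4,8-dimethyldeca-1,3,7,9-tetraen-1-yl]-4,4,5,5-tetramethyl-1,3,2-dioxaborolane | C=C/C(C)=C/CC/C(C)=C/C=C/B1OC(C)(C)C(C)(C)O1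
F5 | step 2 | (S)-5-vinyldihydrofuran-2(3H)-one | C=C[C@@H]1CCC(=O)O1
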